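## Retrosynthetic overview

1. The two (Z)-hex-2-enoates come last, by Lindlar reduction of a 3,9-bis(hex-2-ynoate). Before that: 8α-OH by bulky-hydride reduction of an 8-ketone, the C7 isopropenyl group by enolate alkenylation, 9α-OH and the trans ring fusion by Birch reduction and enolate hydroxylation of a Δ9(10)-en-8-one, and 3α-OH/4β-CH3 from a C3=C4 alkene (α-epoxide, radical opening).
2. Key disconnection: ring A is cut at C1–C2 and C3–C4. The two-carbon unit C2–C3 is a heteroaryl vinyl sulfone, inserted between C1 and C4 of ring-B enone 9 by vinylogous Michael addition (C1–C2) and intramolecular Julia–Kocienski olefination (C3=C4).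
3. Enabling feature: in 9 the C1 methyl on C10 is the only γ-position of the C8=O/C9=C10 enone that carries hydrogen, because the ring γ-carbon C5 is quaternary. The acetyl carbonyl C4 on C5 lies four atoms away, so a C1 nucleophile and a C4 electrophile are placed to close a six-membered ring over two carbons.
4. Ring order: ring B first (Michael addition, then desymmetrising aldol condensation of an achiral diacetyl triketone, which sets C5), ring A second (key step). All other stereocentres are derived from C5.

Key step: step 5

Remark on numbering: eremophilane numbers are used from compound 8 onward (ring A = C1–C5 and C10; ring B = C5–C10; C14 = methyl on C5; C15 = methyl on C4; C11–C13 = isopropenyl on C7). β means the face of the C5 methyl and α the opposite face; the SMILES strings are authoritative.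

Assumption: proline is taken to select between the two acetyl groups of 8; whichever catalyst enantiomer delivers (S)-9 is used.

## Route

Step 1
Reactants: 1 1-phenyl-1H-tetrazole-5-thiol; 2 1,2-dibromoethane
Product: 3 5-[(2-bromoethyl)sulfanyl]-1-phenyl-1H-tetrazole
Conditions: K2CO3, MeCN, 60 °C (2 in fivefold excess)
Reagents that add atoms: none
Why: SN2 S-alkylation of the acidic tetrazolethiol, where the excess of dibromide should suppress double substitution.

Step 2
Reactants: 3 5-[(2-bromoethyl)sulfanyl]-1-phenyl-1H-tetrazole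
Product: 5 5-(ethenylsulfonyl)-1-phenyl-1H-tetrazole, via bromoethyl sulfone 4 (not isolated)
Conditions: mCPBA (2.3 equiv), CH2Cl2, 0 → 23 °C; then Et3N, 0 °C
Reagents that add atoms: 3-chloroperoxybenzoic acid, OOC(=O)c1cccc(Cl)c1
Why: Peracid oxidation of the sulfide to the sulfone followed by E1cB dehydrobromination of the β-bromo sulfone should give the vinyl sulfone.

Step 3
Reactants: 6 3-methylpentane-2,4-dione; 7 but-3-en-2-one
Product: 8 3-acetyl-3-methylheptane-2,6-dione
Conditions: FeCl3·6H2O (cat.), neat, 23 °C
Reagents that add atoms: none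
Why: Iron-catalysed Michael addition of the 2-substituted 1,3-diketone under neutral conditions, which should avoid retro-Claisen deacetylation of the product.

Step 4
Reactants: 8 3-acetyl-3-methylheptane-2,6-dione
Product: 9 (S)-4-acetyl-3,4-dimethylcyclohex-2-en-1-one
Conditions: proline (30 mol %, the enantiomer that gives 9), HClO4 (cat.), MeCN, 80 °C
Reagents that add atoms: none
Why: Hajos–Parrish–Eder–Sauer–Wiechert-type intramolecular aldol condensation, in which the proline enamine of the unhindered 3-oxobutyl ketone should attack one of the two enantiotopic acetyl carbonyls (setting quaternary C5 as S) and dehydration closes ring B as the enone.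

Step 5
Reactants: 9 (S)-4-acetyl-3,4-dimethylcyclohex-2-en-1-one; 5 5-(ethenylsulfonyl)-1-phenyl-1H-tetrazole
Product: 11 (4aR)-4a,5-dimethyl-4,4a,7,8-tetrahydronaphthalen-2(3H)-one (11,12,13-trinoreremophila-3,9-dien-8-one), via Michael adduct 10 (not isolated)
Conditions: 9-amino-9-deoxy-epi-quinine (20 mol %), 2-fluorobenzoic acid (40 mol %), toluene, 40 °C; then KN(SiMe3)2, THF, −78 → 0 °C
Reagents that add atoms: none
Why: Proposed new method: the primary amine should condense with the enone carbonyl C8 of 9 to the linear dienamine, whose only γ-hydrogens are on the C1 methyl, so its terminal carbon C1 adds to vinyl sulfone 5 (C1–C2 bond) and hydrolysis gives 10; KN(SiMe3)2 then deprotonates C3 next to the sulfone, the carbanion adds to the acetyl carbonyl C4, and Smiles transfer of the tetrazole to oxygen with loss of SO2 and tetrazolone gives the C3=C4 double bond (Julia–Kocienski olefination). The closest known reaction types are the amine-catalysed vinylogous (dienamine) Michael addition of 3-methylcyclohex-2-enones through the exocyclic γ-carbon to nitroalkenes, the amine-catalysed Michael addition to heteroaryl vinyl sulfones followed by Julia–Kocienski olefination, and the Michael–Wittig (Schweizer) annulation. Ring A is closed by 6-exo-trig addition of the C3 carbanion to the C4 ketone. No stereocentre is created: quaternary C5 from step 4 cannot epimerise and is carried through, and the new C3=C4 alkene is the handle for C3 and C4 in steps 6 and 7. The step needs attack through C1 and not through C9 or C7, which the linear dienamine of a β-methyl enone with a blocked ring γ-position should give, and condensation at the enone and not at the acetyl carbonyl, which the hindrance of the acetyl group next to quaternary C5 should secure. Closure on the enone carbonyl instead is excluded because it would put the new alkene at a bridgehead.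

Step 6
Reactants: 11 (4aR)-4a,5-dimethyl-4,4a,7,8-tetrahydronaphthalen-2(3H)-one
Product: 12 3α,4α-epoxy-11,12,13-trinoreremophil-9-en-8-one
Conditions: mCPBA (1.05 equiv), NaHCO3, CH2Cl2, 0 °C
Reagents that add atoms: 3-chloroperoxybenzoic acid, OOC(=O)c1cccc(Cl)c1
Why: Prilezhaev epoxidation, in which the electron-rich trisubstituted C3=C4 alkene should react in preference to the enone alkene and from the α face, opposite the adjacent C5 methyl.

Step 7
Reactants: 12 3α,4α-epoxy-11,12,13-trinoreremophil-9-en-8-one
Product: 13 3α-hydroxy-11,12,13-trinoreremophil-9-en-8-one (4β-methyl)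
Conditions: Cp2TiCl2 (20 mol %), Mn, 2,4,6-collidine·HCl, cyclohexa-1,4-diene, THF, 23 °C
Reagents that add atoms: none
Why: Titanocene-catalysed reductive radical epoxide opening, in which Cp2TiCl (trivalent titanium) cleaves the C4–O bond to the tertiary radical, and this should take a hydrogen atom on the α face opposite the adjacent C5 methyl to give the 3α-alcohol with the 4β-methyl group.

Step 8
Reactants: 13 3α-hydroxy-11,12,13-trinoreremophil-9-en-8-one
Product: 15 3α,9α-dihydroxy-11,12,13-trinoreremophilan-8-one (10α-H), via dilithium enolate 14 (not isolated)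
Conditions: Li, t-BuOH (1 equiv), NH3(l)/THF, −78 °C; isoprene; NH3 removed; 2-(phenylsulfonyl)-3-phenyloxaziridine, THF, −78 °C; aq. NH4Cl
Reagents that add atoms: trans-2-(phenylsulfonyl)-3-phenyloxaziridine, O=S(=O)(c1ccccc1)N1OC1c1ccccc1
Why: Birch-type dissolving-metal reduction should protonate C10 axially to the trans-fused, regiospecific C8–C9 enolate, which the oxaziridine should hydroxylate at C9 on the α face opposite the 1,3-related C5 methyl (also the more stable equatorial position).

Step 9
Reactants: 15 3α,9α-dihydroxy-11,12,13-trinoreremophilan-8-one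
Product: 16 3α,9α-bis(tert-butyldimethylsilyloxy)-11,12,13-trinoreremophilan-8-one
Conditions: TBSOTf (2.4 equiv), 2,6-lutidine, CH2Cl2, −78 → 0 °C
Reagents that add atoms: tert-butyldimethylsilyl trifluoromethanesulfonate, CC(C)(C)[Si](C)(C)OS(=O)(=O)C(F)(F)F
Why: Silyl ether formation protects both secondary alcohols for the enolate and hydride steps.

Step 10
Reactants: 16 3α,9α-bis(tert-butyldimethylsilyloxy)-11,12,13-trinoreremophilan-8-one; 17 2-bromopropene
Product: 19 3α,9α-bis(tert-butyldimethylsilyloxy)eremophil-11-en-8-one (7α-isopropenyl), via lithium enolate 18 (not isolated)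
Conditions: LiN(i-Pr)2, THF, −78 °C; then Pd2(dba)3 (cat.), P(t-Bu)3 (cat.), −78 → 23 °C
Reagents that add atoms: none
Why: Palladium-catalysed α-alkenylation of the kinetic C7 lithium enolate (enolate cross-coupling), where deprotonation should occur at the unhindered CH2 and not at the silyloxy-bearing C9, and the isopropenyl group should end equatorial (α) because the axial position is 1,3-diaxial to the C5 methyl.

Step 11
Reactants: 19 3α,9α-bis(tert-butyldimethylsilyloxy)eremophil-11-en-8-one
Product: 20 3α,9α-bis(tert-butyldimethylsilyloxy)eremophil-11-en-8α-ol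
Conditions: LiBH(s-Bu)3, THF, −78 °C; aq. NH4Cl
Reagents that add atoms: none
Why: Bulky-hydride ketone reduction, in which LiBH(s-Bu)3 should attack from the equatorial direction and give the axial 8α-alcohol, cis to both equatorial neighbours.

Step 12
Reactants: 20 3α,9α-bis(tert-butyldimethylsilyloxy)eremophil-11-en-8α-ol
Product: 21 eremophil-11-ene-3α,8α,9α-triol
Conditions: Bu4NF, THF, 0 → 23 °C
Reagents that add atoms: none
Why: Fluoride-mediated cleavage of both silyl ethers.

Step 13
Reactants: 21 eremophil-11-ene-3α,8α,9α-triol; 22 hex-2-ynoic acid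
Product: 23 eremophil-11-ene-3α,8α,9α-triol 3,9-bis(hex-2-ynoate)
Conditions: 22 (2.2 equiv), DCC, DMAP (cat.), CH2Cl2, −20 → 0 °C
Reagents that add atoms: none
Why: Steglich esterification, in which the two equatorial alcohols at C3 and C9 should be acylated in preference to the axial 8-hydroxyl flanked on both sides; the alkynoic acid is used because a (Z)-enoic acid could isomerise during acylation.

Step 14
Reactants: 23 eremophil-11-ene-3α,8α,9α-triol 3,9-bis(hex-2-ynoate)
Product: 24 eremophil-11-ene-3α,8α,9α-triol 3,9-bis[(2Z)-hex-2-enoate] (target)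
Conditions: H2 (1 atm), Pd/CaCO3 poisoned with Pb(OAc)2, quinoline, EtOAc, 23 °C
Reagents that add atoms: none
Why: Lindlar semihydrogenation, where syn addition of hydrogen to both ynoates should give the two (Z)-enoates and the poisoned catalyst should leave the 1,1-disubstituted isopropenyl alkene untouched.

## Compound list

1 | 1-phenyl-1H-tetrazole-5-thiol | Sc1nnnn1-c1ccccc1 | starting material
2 | 1,2-dibromoethane | BrCCBr | starting material
3 | 5-[(2-bromoethyl)sulfanyl]-1-phenyl-1H-tetrazole | BrCCSc1nnnn1-c1ccccc1 | intermediate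
4 | 5-[(2-bromoethyl)sulfonyl]-1-phenyl-1H-tetrazole | BrCCS(=O)(=O)c1nnnn1-c1ccccc1 | intermediate (not isolated)
5 | 5-(ethenylsulfonyl)-1-phenyl-1H-tetrazole | C=CS(=O)(=O)c1nnnn1-c1ccccc1 | intermediate
6 | 3-methylpentane-2,4-dione | CC(=O)C(C)C(C)=O | starting material
7 | but-3-en-2-one | C=CC(C)=O | starting material
8 | 3-acetyl-3-methylheptane-2,6-dione | CC(=O)CCC(C)(C(C)=O)C(C)=O | intermediate
9 | (S)-4-acetyl-3,4-dimethylcyclohex-2-en-1-one | CC1=CC(=O)CC[C@]1(C)C(C)=O | intermediate
10 | (S)-4-acetyl-4-methyl-3-{3-[(1-phenyl-1H-tetrazol-5-yl)sulfonyl]propyl}cyclohex-2-en-1-one | O=S(=O)(CCCC1=CC(=O)CC[C@]1(C)C(C)=O)c2nnnn2-c3ccccc3 | intermediate (not isolated)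
11 | (4aR)-4a,5-dimethyl-4,4a,7,8-tetrahydronaphthalen-2(3H)-one | C1C[C@]2(C)C(C)=CCCC2=CC1=O | intermediate
12 | 3α,4α-epoxy-11,12,13-trinoreremophil-9-en-8-one | C1C[C@]2(C)[C@]3(C)O[C@@H]3CCC2=CC1=O | intermediate
13 | 3α-hydroxy-11,12,13-trinoreremophil-9-en-8-one (4β-methyl) | C1C[C@]2(C)[C@@H](C)[C@H](O)CCC2=CC1=O | intermediate
14 | dilithium 3α-oxido-11,12,13-trinoreremophil-8-en-8-olate (10α-H) | C1C[C@]2(C)[C@@H](C)[C@H]([O-])CC[C@H]2C=C1[O-].[Li+].[Li+] | intermediate (not isolated)
15 | 3α,9α-dihydroxy-11,12,13-trinoreremophilan-8-one (10α-H) | C1C[C@]2(C)[C@@H](C)[C@H](O)CC[C@H]2[C@H](O)C1=O | intermediate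
16 | 3α,9α-bis(tert-butyldimethylsilyloxy)-11,12,13-trinoreremophilan-8-one | C1C[C@]2(C)[C@@H](C)[C@H](O[Si](C)(C)C(C)(C)C)CC[C@H]2[C@H](O[Si](C)(C)C(C)(C)C)C1=O | intermediate
17 | 2-bromopropene | C=C(C)Br | starting material
18 | lithium 3α,9α-bis(tert-butyldimethylsilyloxy)-11,12,13-trinoreremophil-7-en-8-olate | [Li+].[O-]C1=CC[C@]2(C)[C@@H](C)[C@H](O[Si](C)(C)C(C)(C)C)CC[C@H]2[C@@H]1O[Si](C)(C)C(C)(C)C | intermediate (not isolated)
19 | 3α,9α-bis(tert-butyldimethylsilyloxy)eremophil-11-en-8-one (7α-isopropenyl) | C=C(C)[C@@H]1C[C@]2(C)[C@@H](C)[C@H](O[Si](C)(C)C(C)(C)C)CC[C@H]2[C@H](O[Si](C)(C)C(C)(C)C)C1=O | intermediate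
20 | 3α,9α-bis(tert-butyldimethylsilyloxy)eremophil-11-en-8α-ol | C=C(C)[C@@H]1C[C@]2(C)[C@@H](C)[C@H](O[Si](C)(C)C(C)(C)C)CC[C@H]2[C@H](O[Si](C)(C)C(C)(C)C)[C@@H]1O | intermediate
21 | eremophil-11-ene-3α,8α,9α-triol | C=C(C)[C@@H]1C[C@]2(C)[C@@H](C)[C@H](O)CC[C@H]2[C@H](O)[C@@H]1O | intermediate
22 | hex-2-ynoic acid | CCCC#CC(=O)O | starting material
23 | eremophil-11-ene-3α,8α,9α-triol 3,9-bis(hex-2-ynoate) | C=C(C)[C@@H]1C[C@]2(C)[C@@H](C)[C@H](OC(=O)C#CCCC)CC[C@H]2[C@H](OC(=O)C#CCCC)[C@@H]1O | intermediate
24 | eremophil-11-ene-3α,8α,9α-triol 3,9-bis[(2Z)-hex-2-enoate] | C=C(C)[C@@H]1C[C@]2(C)[C@@H](C)[C@H](OC(=O)/C=C\CCC)CC[C@H]2[C@H](OC(=O)/C=C\CCC)[C@@H]1O | target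

## Step count and risks

Total step count: 14. Longest linear sequence: 12 steps (6 → 24 through steps 3 to 14; the branch from 1 through steps 1, 2 and 5 to 14 is equally long).

Steps most likely to fail:

Step 5 (Proposed new method). The risk is wrong site selectivity in the carbon–carbon bond formation (attack through C9 or C7 instead of C1, or consumption of the vinyl sulfone by the amine), or a stalled ring closure of the sulfonyl carbanion on the hindered acetyl group. The fallback makes the same two bonds by a Schweizer annulation with C1 activated by a nitro group, using known reaction types. It sets out from 9: radical bromination of the only allylic methyl group (NBS, AIBN, PhCF3, 80 °C) should give (S)-4-acetyl-3-(bromomethyl)-4-methylcyclohex-2-en-1-one F1. Kornblum displacement (NaNO2, phloroglucinol, DMF) should give (S)-4-acetyl-4-methyl-3-(nitromethyl)cyclohex-2-en-1-one F2. Its nitronate (KOt-Bu, 2.2 equiv, THF) should add through C1 to vinyltriphenylphosphonium bromide, and the ylide so formed should close on the acetyl carbonyl by intramolecular Wittig reaction to (4aR)-4a,5-dimethyl-8-nitro-4,4a,7,8-tetrahydronaphthalen-2(3H)-one F3 (mixture at the nitro-bearing carbon). Radical denitration (Bu3SnH, AIBN, toluene, 110 °C; DBU to bring any β,γ-unsaturated isomer back into conjugation) comes back to the route at 11.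

Step 4. The risk is poor discrimination between the two enantiotopic acetyl groups of a conformationally mobile triketone, so that C5 is formed with low enantiomeric purity. The fallback gives up catalyst control and resolves: from 8, cyclisation without stereocontrol (pyrrolidine, AcOH, toluene, reflux) should give racemic 4-acetyl-3,4-dimethylcyclohex-2-en-1-one F4, which is separated by preparative chromatography on a chiral stationary phase. The (S)-enantiomer is 9, where the route is rejoined, and (R)-4-acetyl-3,4-dimethylcyclohex-2-en-1-one F5 is set aside.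

Step 10. The risk is equilibration of the enolate towards C9, or migration of the new double bond into conjugation with the ketone under the basic coupling conditions. The fallback introduces the isopropenyl group by cross-coupling on an enone. From 16, dehydrogenation (IBX, DMSO, 70 °C) should give 3α,9α-bis(tert-butyldimethylsilyloxy)-11,12,13-trinoreremophil-6-en-8-one F6. α-Iodination (I2, pyridine, CH2Cl2) should give the 7-iodo enone 3α,9α-bis(tert-butyldimethylsilyloxy)-7-iodo-11,12,13-trinoreremophil-6-en-8-one F7. Suzuki–Miyaura coupling with isopropenylboronic acid pinacol ester (PdCl2(dppf), K3PO4, aqueous dioxane) should give 3α,9α-bis(tert-butyldimethylsilyloxy)eremophila-6,11-dien-8-one F8. Conjugate reduction of the ring enone with [(Ph3P)CuH]6 (benzene, then aqueous NH4Cl) comes back to the route at 19.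

Further compounds
F1 | step 5 | (S)-4-acetyl-3-(bromomethyl)-4-methylcyclohex-2-en-1-one | BrCC1=CC(=O)CC[C@]1(C)C(C)=O
F2 | step 5 | (S)-4-acetyl-4-methyl-3-(nitromethyl)cyclohex-2-en-1-one | O=[N+]([O-])CC1=CC(=O)CC[C@]1(C)C(C)=O
F3 | step 5 | (4aR)-4a,5-dimethyl-8-nitro-4,4a,7,8-tetrahydronaphthalen-2(3H)-one | C1C[C@]2(C)C(C)=CCC([N+](=O)[O-])C2=CC1=O
F4 | step 4 | racemic 4-acetyl-3,4-dimethylcyclohex-2-en-1-one | CC1=CC(=O)CCC1(C)C(C)=O
F5 | step 4 | (R)-4-acetyl-3,4-dimethylcyclohex-2-en-1-one | CC1=CC(=O)CC[C@@]1(C)C(C)=O
F6 | step 10 | 3α,9α-bis(tert-butyldimethylsilyloxy)-11,12,13-trinoreremophil-6-en-8-one | C1=C[C@]2(C)[C@@H](C)[C@H](O[Si](C)(C)C(C)(C)C)CC[C@H]2[C@H](O[Si](C)(C)C(C)(C)C)C1=O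
F7 | step 10 | 3α,9α-bis(tert-butyldimethylsilyloxy)-7-iodo-11,12,13-trinoreremophil-6-en-8-one | IC1=C[C@]2(C)[C@@H](C)[C@H](O[Si](C)(C)C(C)(C)C)CC[C@H]2[C@H](O[Si](C)(C)C(C)(C)C)C1=O
F8 | step 10 | 3α,9α-bis(tert-butyldimethylsilyloxy)eremophila-6,11-dien-8-one | C=C(C)C1=C[C@]2(C)[C@@H](C)[C@H](O[Si](C)(C)C(C)(C)C)CC[C@H]2[C@H](O[Si](C)(C)C(C)(C)C)C1=O
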